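The earlier runs and the new flask are simulated with constants of no real substance, noise included.

The maple run, at 22 °C, shows 89.7% of its converted substrate as target at 8.00 h. The larch run shows less at its last reading, and the flask asked about is larch carried on.

in all of them: free enzyme 0.035 mol%

| flask | substrate | temperature | remark | time |
|---|---|---|---|---|
| larch | 0.10 M | 37 °C | the very flask that is asked about, followed so far |  |
| maple | 0.050 M | 22 °C | run made earlier |  |
| flask | 0.10 M | 37 °C |  | 20 h |

| run | time / h | target / % | substrate / % |
|---|---|---|---|
| larch | 1.50 | 19.6 | 77.5 |
| larch | 2.50 | 32.1 | 66.9 |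
| larch | 4.00 | 44.1 | 48.7 |
| larch | 6.00 | 56.4 | 33.2 |
| larch | 8.00 | 61.6 | 20.8 |
| larch | 12.0 | 66.3 | 8.8 |
| larch | 20.0 | 63.5 | 0.4 |
| maple | 1.00 | 4.2 | 97.1 |
| maple | 2.00 | 3.0 | 94.4 |
| maple | 3.00 | 3.6 | 93.2 |
| maple | 5.00 | 8.7 | 91.3 |
| maple | 6.00 | 11.7 | 89.2 |
| maple | 8.00 | 14.0 | 84.4 |

(each reading ± 1 percentage point)

- north: at 20 h take out 90% of the target then present, then wait 10 h
- north-west: at 20 h raise the temperature by 15 K, then wait 10 h
- south-west: change nothing and wait 10 h more
- east: at 20 h add free enzyme, 50.0% of the amount charged, then wait 10 h

- target that was removed still counts
- additions bring no volume worth counting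

- target, in percent of the substrate first charged, at 20 h
- what to do for the largest gain in target; "none" if nothing gains more than 2 percentage points (north / north-west / south-west / east / none)
- target present, with what was taken out counted in, in percent of the substrate first charged, after north
- target present, with what was taken out counted in, in percent of the substrate first charged, after south-west

**Follow one molecule that has left substrate in larch. Where is it?**
As target, or in an unseen form, since the two readings do not add up to the charge. Target divided by the fraction of the charge no longer substrate is the keep share, 63.8% in larch at 20.0 h.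

**Has it stopped falling?**
That is not proven. It reads 87.1% at 1.50 h, 72.7% at 12.0 h, then 63.8%. I assume that the two forms trade both ways and that this is close to their balance, which would be thermodynamic control.

**What stands at the asked time?**
The larch reading, 63.5%, with its scatter of 1 percentage point.

**And after waiting?**
With substrate at 0.4%, the keep share of the charge: about 63.8%.

**And after north?**
The part taken out, 57.1% of the charge, is safe. The remaining 42.9% forks again at the keep share, so I reckon 84.5% in total.

**The weak spot?**
If the unseen form cannot return, that reckoning fails.

The forecast gives 63.8% (62.3% to 65.3%) for now and chooses north. It puts north at 74% (61% to 81%) and south-west at 57% (50% to 61%), on the ground that “Removing target should pull side product back”. My two figures stand above its ranges.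

The flask gives 64.6% at 20 h, and the best choice is north, with 82.2% after north and 63.2% after south-west. North gains 18 points, more than north-west with 12 points.

    free enzyme → unfolded enzyme (k = 1.40 × 10⁻⁶ s⁻¹, Ea = 181 kJ mol⁻¹)
    complex → free enzyme + target (k = 0.290 s⁻¹, Ea = 80.0 kJ mol⁻¹)
    target ⇌ isomer of the product (K = 0.590, k = 2.20 × 10⁻⁵ s⁻¹, Ea = 96.0 kJ mol⁻¹, ΔH = −36.0 kJ mol⁻¹)
    substrate + free enzyme ⇌ complex (K = 7.50 M⁻¹, k = 490 M⁻¹ s⁻¹, Ea = 36.0 kJ mol⁻¹, ΔH = 6.00 kJ mol⁻¹)
    (constants at 37 °C)

The unseen form is isomer of the product, and the keep share sits 0.60 points above the south-west result and north lands 2.3 points under my reckoning. The main reason for the choice of north is the conversion of target into isomer of the product, both ways: in the run without it, target at 20 h stands at 98.9%, against 64.6%. The backward run from isomer of the product to target is a part of this: in the run without that part, target at 20 h stands at 31.7%.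

In the neighbour flask stopped at 5.0 h, substrate stands at 40.3%, so the keep share gives 38.1% target. The computed flask holds 50.4%, a share of 84.5%, which stands above the keep share.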